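**Plan**

- Retrosynthesis: the C5–O bond is traced back to a C5–B bond; the C2=C3 double bond is cut by a retro-aldol condensation to an acyclic 1,5-keto aldehyde whose carbonyl carbons C1 and C3 are masked as terminal alkenes; the C5–chain bond and the C6–C1 bond are then cut together, leaving nonadecyl pinacol boronate, a 2-lithio-1,4-pentadiene and 2-bromopropene.
- Enabling feature: in the one carbocycle (C1 carbonyl, C2=C3, C4, C5 carbinol, C6) the only stereocentre, C5, bears oxygen and three CH2 groups (C4, C6 and the first chain carbon). A carbonyl addition could hardly tell these apart, but they can be placed one after another on a carbon next to boron.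
- Forward: hydroboration gives the C19 boronic ester, the dienyllithium adds to it, and a palladium-catalysed three-component coupling with 2-bromopropene joins chain, allyl arm and methallyl arm at C5 in an acyclic tertiary boronate.
- Double ozonolysis and an amine-salt aldol condensation then close the six-membered ring, the only ring, through C2–C3.
- Boron stays on C5 to the last step as a stand-in for the tertiary hydroxyl that cannot leave, so neither retro-aldol cleavage nor dehydration to 3-nonadecylphenol can interfere with ring formation; C–B oxidation with retention ends the route.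
- Stereochemistry: C5 is set once, by the chiral ferrocenyl bisphosphine on palladium in the coupling (face selection of the ate-complex alkene, anti migration), and is quaternary from then on.

Key step: step 3

Assumption (chemistry): the (Rp,Rp) antipode of the ferrocenyl bisphosphine named in step 3 is taken to be the one that leads to the R boronate; both antipodes are commercial, and the mirror-image ligand is used if the sense of induction proves opposite.

**Route**

Step 1
Reactants: 1 1-nonadecene
Product: 2 4,4,5,5-tetramethyl-2-nonadecyl-1,3,2-dioxaborolane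
Conditions: HBpin (1.2 equiv), [IrCl(cod)]2 (1.5 mol %), dppm (3 mol %), CH2Cl2, rt
Reagents that add atoms: pinacolborane, [H]B1OC(C)(C)C(C)(C)O1
Why: Iridium-catalysed hydroboration of a terminal alkene with pinacolborane places boron on the terminal carbon only, so the linear C19 boronic ester should form without isomers and without any stereocentre.

Step 2
Reactants: 3 2,3-dibromopropene; 4 vinylmagnesium bromide
Product: 5 2-bromopenta-1,4-diene
Conditions: CuI (5 mol %), THF, −10 °C to rt
Reagents that add atoms: none
Why: Copper-catalysed allylic substitution by the vinyl Grignard reagent is much faster at the allylic C–Br bond than any reaction at the vinylic one, and direct and allylically transposed attack converge on the same 2-bromo-1,4-diene.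

Step 3
Reactants: 5 2-bromopenta-1,4-diene; 2 4,4,5,5-tetramethyl-2-nonadecyl-1,3,2-dioxaborolane; 6 2-bromopropene
Product: 9 2-[(4R)-2-methyl-4-(prop-2-en-1-yl)tricos-1-en-4-yl]-4,4,5,5-tetramethyl-1,3,2-dioxaborolane, via penta-1,4-dien-2-yllithium 7 (not isolated), via lithium boron ate complex 8 (not isolated)
Conditions: t-BuLi (2.0 equiv), Et2O, −78 °C; then 2, −78 °C to rt; Et2O replaced by THF; 6 (1.2 equiv), Pd(OAc)2 (3 mol %), (Rp,Rp)-1,1'-bis[bis(4-methoxy-3,5-dimethylphenyl)phosphino]-2,2'-bis[(S)-α-(dimethylamino)benzyl]ferrocene (3.6 mol %), KOTf (potassium trifluoromethanesulfonate, 2 equiv), THF, 60 °C, sealed vessel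
Reagents that add atoms: none
Why: Bromine–lithium exchange on 5 gives alkenyllithium 7, which adds to the boron of 2 to give the four-coordinate ate complex 8; zerovalent palladium, formed from Pd(OAc)2 and the bisphosphine, inserts into the C–Br bond of 6, the cationic divalent isopropenylpalladium binds the 1,1-disubstituted alkene of 8 and induces the 1,2-shift of nonadecyl from boron to the α-carbon anti to the metal (chain–C5 bond), and reductive elimination from the resulting alkylpalladium forms the C6–C1 bond. The closest known reaction is the palladium-catalysed enantioselective conjunctive cross-coupling of α-substituted alkenylboron ate complexes with C(sp2) electrophiles, which gives tertiary boronic esters; only the α-substituent (allyl in place of a simple alkyl group) is new here. No ring is closed in this step. The new stereocentre C5 is under catalyst control: the chiral bisphosphine on palladium selects one face of the ate-complex alkene, whose α-carbon carries the very different boronate and allyl groups, and the stereospecific anti migration turns that choice into the R boronate. The step needs conjunctive coupling to win over direct transfer of the dienyl group to palladium and over Heck insertion into the pendant allyl alkene; the electron-rich ate-complex alkene is the best π-donor available to the cationic metal, the alkylpalladium formed has a quaternary β-carbon and so no β-hydrogen to lose, and KOTf removes bromide from palladium so that the alkene-binding site stays open.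

Step 4
Reactants: 9 2-[(4R)-2-methyl-4-(prop-2-en-1-yl)tricos-1-en-4-yl]-4,4,5,5-tetramethyl-1,3,2-dioxaborolane
Product: 10 (3R)-3-(2-oxopropyl)-3-(4,4,5,5-tetramethyl-1,3,2-dioxaborolan-2-yl)docosanal
Conditions: O3, CH2Cl2, −78 °C, stopped at first persistent blue; then PPh3 (2.5 equiv), −78 °C to rt
Reagents that add atoms: ozone, [O-][O+]=O
Why: Ozonolysis with reductive work-up cleaves both terminal alkenes to the methyl ketone and the aldehyde, while the hindered tertiary pinacol boronate, a weak Lewis acid with no π-bond, should survive ozone at −78 °C, and the quaternary stereocentre cannot epimerise.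

Step 5
Reactants: 10 (3R)-3-(2-oxopropyl)-3-(4,4,5,5-tetramethyl-1,3,2-dioxaborolan-2-yl)docosanal
Product: 11 (5R)-5-nonadecyl-5-(4,4,5,5-tetramethyl-1,3,2-dioxaborolan-2-yl)cyclohex-2-en-1-one
Conditions: Bn2NH·CF3CO2H (0.3 equiv), toluene, 50 °C
Reagents that add atoms: none
Why: Amine-salt-mediated intramolecular aldol condensation should close the ring because the methyl carbon of the ketone (C2) and the aldehyde carbon (C3) are the only pair that can meet in a six-membered, 6-(enolendo)-exo-trig mode, every other enolisable position leading to a four-membered ring, and water (or dibenzylamine from the Mannich-type adduct) can be lost only across C2–C3 since boron on C5 is neither a leaving group nor a trigger for retro-aldol cleavage, the quaternary stereocentre C5 staying untouched.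

Step 6
Reactants: 11 (5R)-5-nonadecyl-5-(4,4,5,5-tetramethyl-1,3,2-dioxaborolan-2-yl)cyclohex-2-en-1-one
Product: 12 (5S)-5-hydroxy-5-nonadecylcyclohex-2-en-1-one
Conditions: NaBO3·4H2O (3 equiv), THF/H2O (1:1), 0 °C to rt; pH 7 phosphate buffer quench
Reagents that add atoms: sodium perborate, [Na+].[O-]OB=O
Why: Perborate oxidation of a C–B bond proceeds by addition of peroxide to boron and 1,2-shift of carbon to oxygen with retention, so the R boronate gives the S alcohol (the descriptor changes only because oxygen outranks carbon), and the mild, hydroxide-free medium that is standard for turning tertiary β-boryl ketones into β-hydroxy ketones should leave the enone unepoxidised and the new aldol unit intact.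

**Compound list**

1 | 1-nonadecene | C=CCCCCCCCCCCCCCCCCC | starting material
2 | 4,4,5,5-tetramethyl-2-nonadecyl-1,3,2-dioxaborolane | CCCCCCCCCCCCCCCCCCCB1OC(C)(C)C(C)(C)O1 | intermediate
3 | 2,3-dibromopropene | C=C(Br)CBr | starting material
4 | vinylmagnesium bromide | C=C[Mg]Br | starting material
5 | 2-bromopenta-1,4-diene | C=CCC(Br)=C | intermediate
6 | 2-bromopropene | CC(Br)=C | starting material
7 | penta-1,4-dien-2-yllithium | [Li]C(=C)CC=C | intermediate
8 | lithium nonadecyl(penta-1,4-dien-2-yl)(pinacolato)borate (ate complex) | [Li+].CCCCCCCCCCCCCCCCCCC[B-]1(OC(C)(C)C(C)(C)O1)C(=C)CC=C | intermediate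
9 | 2-[(4R)-2-methyl-4-(prop-2-en-1-yl)tricos-1-en-4-yl]-4,4,5,5-tetramethyl-1,3,2-dioxaborolane | CCCCCCCCCCCCCCCCCCC[C@](B1OC(C)(C)C(C)(C)O1)(CC=C)CC(C)=C | intermediate
10 | (3R)-3-(2-oxopropyl)-3-(4,4,5,5-tetramethyl-1,3,2-dioxaborolan-2-yl)docosanal | CCCCCCCCCCCCCCCCCCC[C@](B1OC(C)(C)C(C)(C)O1)(CC=O)CC(C)=O | intermediate
11 | (5R)-5-nonadecyl-5-(4,4,5,5-tetramethyl-1,3,2-dioxaborolan-2-yl)cyclohex-2-en-1-one | CCCCCCCCCCCCCCCCCCC[C@]1(B2OC(C)(C)C(C)(C)O2)CC=CC(=O)C1 | intermediate
12 | (5S)-5-hydroxy-5-nonadecylcyclohex-2-en-1-one | CCCCCCCCCCCCCCCCCCC[C@]1(O)CC=CC(=O)C1 | target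

**Step count**

Total steps: 6. Longest linear sequence: 5 steps (1 → 2 → 9 → 10 → 11 → 12, or equally 3 → 5 → 9 → 10 → 11 → 12).

**Steps most likely to fail**

1. Step 3. The dienyl group may be transferred directly to palladium (Suzuki–Miyaura pathway) instead of inducing the metallate shift. Proton transfer from the doubly allylic CH2 may consume the alkenyllithium before boron captures it. Face selection may also drop when the α-substituent is allyl. Fallback, setting out from 1 and rejoining at 11: hydroboration of 1 with 9-BBN (THF) gives 9-nonadecyl-9-borabicyclo[3.3.1]nonane F1. This is coupled in the same flask with 3-bromocyclohex-2-en-1-one (PdCl2(dppf), K3PO4, THF/DMF/H2O, 50 °C; B-alkyl Suzuki–Miyaura coupling) to give 3-nonadecylcyclohex-2-en-1-one F2. Copper-catalysed enantioselective conjugate borylation (B2pin2, [Cu(MeCN)4]PF6, the enantiomer of 2,3-bis(tert-butylmethylphosphino)quinoxaline that leads to the R product, LiOt-Bu, DMSO, rt), a well-precedented entry to tertiary β-boryl cyclohexanones, should give (3R)-3-nonadecyl-3-(4,4,5,5-tetramethyl-1,3,2-dioxaborolan-2-yl)cyclohexan-1-one F3. Kinetic enolisation away from the quaternary carbon (LiN(i-Pr)2, Me3SiCl, THF, −78 °C) gives trimethyl{[(5R)-5-nonadecyl-5-(4,4,5,5-tetramethyl-1,3,2-dioxaborolan-2-yl)cyclohex-1-en-1-yl]oxy}silane F4. Saegusa–Ito oxidation (Pd(OAc)2, MeCN, rt) then gives 11; only this side of the ketone has a β-hydrogen, so the position of the double bond is fixed.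

2. Step 6. Nucleophilic epoxidation of the enone by hydroperoxide may compete with attack at the hindered boron, and the basic medium may induce loss of the new tertiary hydroxyl followed by aromatisation. Fallback, setting out from 11 and rejoining at 12, removes the enone before the C–B oxidation. Luche reduction (NaBH4, CeCl3·7H2O, MeOH, 0 °C) gives (5R)-5-nonadecyl-5-(4,4,5,5-tetramethyl-1,3,2-dioxaborolan-2-yl)cyclohex-2-en-1-ol F5 as a mixture of C1 epimers, which is of no consequence. Oxidation with NaOH/H2O2 (THF, 0 °C), to which an allylic alcohol is inert, gives (1S)-1-nonadecylcyclohex-4-ene-1,3-diol F6. MnO2 (CH2Cl2, rt) oxidises only the secondary allylic hydroxyl and gives 12.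

3. Step 4. Oxygen may be transferred to boron from ozone or from the carbonyl oxide generated two atoms away, and the β-boryl aldehyde may decompose during isolation. Fallback, setting out from 9 and rejoining at 12, moves the C–B oxidation ahead of the alkene cleavage. NaOH/H2O2 (THF, 0 °C to rt) gives (4S)-2-methyl-4-(prop-2-en-1-yl)tricos-1-en-4-ol F7. Ozonolysis (O3, CH2Cl2, −78 °C; PPh3) gives (3S)-3-hydroxy-3-(2-oxopropyl)docosanal F8, which is used crude. Cyclisation with Bn2NH·CF3CO2H (toluene, rt to 40 °C) gives 12 directly. The price is that a free tertiary hydroxyl β to both carbonyl groups is carried through the condensation, so the mildest conditions and short reaction times are required.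

**Further compounds**

F1 | step 3 | 9-nonadecyl-9-borabicyclo[3.3.1]nonane | CCCCCCCCCCCCCCCCCCCB1C2CCCC1CCC2
F2 | step 3 | 3-nonadecylcyclohex-2-en-1-one | CCCCCCCCCCCCCCCCCCCC1=CC(=O)CCC1
F3 | step 3 | (3R)-3-nonadecyl-3-(4,4,5,5-tetramethyl-1,3,2-dioxaborolan-2-yl)cyclohexan-1-one | CCCCCCCCCCCCCCCCCCC[C@]1(B2OC(C)(C)C(C)(C)O2)CCCC(=O)C1
F4 | step 3 | trimethyl{[(5R)-5-nonadecyl-5-(4,4,5,5-tetramethyl-1,3,2-dioxaborolan-2-yl)cyclohex-1-en-1-yl]oxy}silane | CCCCCCCCCCCCCCCCCCC[C@]1(B2OC(C)(C)C(C)(C)O2)CCC=C(O[Si](C)(C)C)C1
F5 | step 6 | (5R)-5-nonadecyl-5-(4,4,5,5-tetramethyl-1,3,2-dioxaborolan-2-yl)cyclohex-2-en-1-ol (C1 epimers) | CCCCCCCCCCCCCCCCCCC[C@]1(B2OC(C)(C)C(C)(C)O2)CC=CC(O)C1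
F6 | step 6 | (1S)-1-nonadecylcyclohex-4-ene-1,3-diol (C3 epimers) | CCCCCCCCCCCCCCCCCCC[C@]1(O)CC=CC(O)C1
F7 | step 4 | (4S)-2-methyl-4-(prop-2-en-1-yl)tricos-1-en-4-ol | CCCCCCCCCCCCCCCCCCC[C@](O)(CC=C)CC(C)=C
F8 | step 4 | (3S)-3-hydroxy-3-(2-oxopropyl)docosanal | CCCCCCCCCCCCCCCCCCC[C@](O)(CC=O)CC(C)=O
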